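**Plan**

1. Target: 8-(2,4-dihydroxy-6-pentylphenoxy)-6-hydroxy-3-pentylisocoumarin. It is achiral, so no stereocentre has to be set.
2. Feature used: in the pendant ring B' the ether carbon C1' lies between the C2' hydroxyl and the C6' pentyl group and para to the C4' hydroxyl. This crowded carbon is therefore bonded to oxygen while still sp3, and ring B' is grown around the oxygen already on C8 of ring A.
3. Retrosynthetic cuts, in order: the O–methyl bond at C6 and the O–ethyl bond at C4'; then C1'–C2', C2'–C3' and C4'–C5' of ring B' (benzannulation of a 4-aryloxycyclobutenone with an ynol ether); then the O8–C(sp3) ether bond; then the two ring bonds of the cyclobutenone formed from 1-heptyne and dichloroketene; then C1–O2 and C3–C4 of the pyranone ring.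
4. Forward order: ring A is bought; the pyranone ring closes by enol-lactonisation; the four-membered ring is made separately by [2+2] cycloaddition; the halves are joined by O-alkylation; ring B' closes last by 6π electrocyclisation.
5. Stereochemistry: the only stereocentres on the way (C4 of the cyclobutenones and transient sp3 carbons in the key step) are racemic and end as arene carbons.

Key step: step 7

Assumption: N-methoxy-N-methylhexanamide and ethoxyacetylene (hexane solution) are taken as catalogue chemicals, and the 4'-oxygen is carried as an ethyl ether so that one BBr3 treatment frees all three phenols.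

**Route**

Step 1
Reactants: 1 1-heptyne; 2 trichloroacetyl chloride
Product: 4 4,4-dichloro-3-pentylcyclobut-2-en-1-one, via dichloroketene 3 (not isolated)
Conditions: Zn–Cu couple, Et2O–DME, slow addition of 2, rt
Reagents that add atoms: none
Why: Zinc dechlorinates 2 to dichloroketene, whose carbonyl carbon bonds to the terminal alkyne carbon in a thermal ketene–alkyne [2+2] cycloaddition, placing the pentyl group on C3 next to the CCl2 carbon, while DME ties up ZnCl2 and limits the 1,3-chloride shift.

Step 2
Reactants: 4 4,4-dichloro-3-pentylcyclobut-2-en-1-one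
Product: 5 4-chloro-3-pentylcyclobut-2-en-1-one (racemic)
Conditions: Zn dust (1.05 equiv), AcOH, TMEDA, EtOH, −10 → 0 °C
Reagents that add atoms: none
Why: In the zinc–acetic acid reduction of an α,α-dichloro ketone the geminal dichloride accepts electrons more readily than the monochloride, so one equivalent of zinc at low temperature with TMEDA buffering should stop after the first chlorine, giving the C4 stereocentre as a racemate that is erased later.

Step 3
Reactants: 6 methyl 2-hydroxy-4-methoxy-6-methylbenzoate
Product: 8 methyl 4-methoxy-2-(methoxymethoxy)-6-methylbenzoate, via sodium phenoxide 7 (not isolated)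
Conditions: NaH (1.2 equiv), DMF, 0 °C; then MOMCl (1.3 equiv), 0 °C → rt
Reagents that add atoms: chloromethyl methyl ether, COCCl
Why: O-alkylation of the sodium phenoxide with the chloromethyl ether (Williamson-type acetal formation) masks the acidic chelated phenol ahead of the lateral metalation.

Step 4
Reactants: 8 methyl 4-methoxy-2-(methoxymethoxy)-6-methylbenzoate; 9 N-methoxy-N-methylhexanamide
Product: 12 methyl 4-methoxy-2-(methoxymethoxy)-6-(2-oxoheptyl)benzoate, via benzylic lithium species 10 (not isolated), via lithium hemiaminal adduct 11 (not isolated)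
Conditions: LiN(iPr)2 (1.1 equiv), THF, −78 °C; then 9, −78 → −40 °C; aq. NH4Cl
Reagents that add atoms: none
Why: Lateral lithiation of the ortho-toluate gives an ester-stabilised benzylic anion that acylates once on the Weinreb amide, because the chelated tetrahedral adduct survives until the quench and keeps the ketone away from base.

Step 5
Reactants: 12 methyl 4-methoxy-2-(methoxymethoxy)-6-(2-oxoheptyl)benzoate
Product: 14 8-hydroxy-6-methoxy-3-pentyl-1H-isochromen-1-one, via phenolic keto ester 13 (not isolated)
Conditions: HCl (cat.), MeOH, 50 °C; evaporate; p-TsOH·H2O (10 mol %), PhMe, 110 °C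
Reagents that add atoms: none
Why: Acid-catalysed transacetalisation removes the MOM group in methanol, and on heating in toluene the benzylic enol of the ketone attacks the neighbouring ester (6-exo-trig enol-lactonisation with loss of methanol) to give the hydrogen-bonded isocoumarin.

Step 6
Reactants: 14 8-hydroxy-6-methoxy-3-pentyl-1H-isochromen-1-one; 5 4-chloro-3-pentylcyclobut-2-en-1-one (racemic)
Product: 15 4-[(6-methoxy-1-oxo-3-pentyl-1H-isochromen-8-yl)oxy]-3-pentylcyclobut-2-en-1-one (racemic)
Conditions: Cs2CO3 (1.2 equiv), 5 (1.2 equiv), MeCN, 0 °C → rt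
Reagents that add atoms: none
Why: In this Williamson etherification of an α-chloro ketone the cesium phenoxide displaces the carbonyl-activated, allylic chloride, and direct and allylic displacement lead to the same constitution because C2 and C4 both flank C1 and C3, the new C4 stereocentre being racemic and lost on aromatisation.

Step 7
Reactants: 15 4-[(6-methoxy-1-oxo-3-pentyl-1H-isochromen-8-yl)oxy]-3-pentylcyclobut-2-en-1-one (racemic); 16 ethoxyacetylene
Product: 21 8-(4-ethoxy-2-hydroxy-6-pentylphenoxy)-6-methoxy-3-pentyl-1H-isochromen-1-one, via aryloxy vinylketene 17 (not isolated), via vinylcyclobutenone 18 (not isolated), via dienylketene 19 (not isolated), via cyclohexadienone 20 (not isolated)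
Conditions: 16 (3 equiv), PhMe, 80 °C, sealed tube
Reagents that add atoms: none
Why: Heating opens 15 by conrotatory four-electron cleavage of C1–C4, the aryloxy donor rotating outward, to give vinylketene 17, and the nucleophilic CH terminus of ynol ether 16 then adds to the ketene carbonyl carbon while the ethoxy-bearing carbon bonds to the ketene alpha carbon in a regioselective [2+2] cycloaddition giving 18. Reversible four-electron opening of 18 gives dienylketene 19, whose disrotatory 6π electrocyclisation joins the ketene carbon (C2') to the aryloxy-bearing terminus (C1') and closes ring B' as cyclohexadienone 20, which tautomerises to phenol 21. This is the Danheiser benzannulation of a cyclobutenone with a heteroatom-substituted alkyne, applied here to a 4-aryloxy member. No stereocentre is created in the product, since the sp3 carbons of 15, 18 and 20 are racemic and become arene carbons. The required pattern (2'-OH, 4'-OEt, 6'-pentyl around C1') is fixed by the polarity of the ynol ether and by the positions of pentyl and aryloxy on the cyclobutenone, and chemoselectivity rests on the ynol ether being a far better ketenophile than the enol-lactone alkene of the isocoumarin. The single hydrogen on C1' lets 20 enolise without expelling the aryloxy group.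

Step 8
Reactants: 21 8-(4-ethoxy-2-hydroxy-6-pentylphenoxy)-6-methoxy-3-pentyl-1H-isochromen-1-one
Product: 22 8-(2,4-dihydroxy-6-pentylphenoxy)-6-hydroxy-3-pentyl-1H-isochromen-1-one
Conditions: BBr3 (8 equiv), CH2Cl2, −78 °C → rt; then H2O
Reagents that add atoms: none
Why: BBr3 coordinates the two alkyl aryl ether oxygens and bromide removes the methyl and ethyl groups (Lewis-acid ether cleavage), whereas the diaryl ether has no sp3 carbon on oxygen and the lactone is known to tolerate these conditions.

**Compound list**

1 | 1-heptyne | C#CCCCCC | starting material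
2 | trichloroacetyl chloride | ClC(Cl)(Cl)C(Cl)=O | starting material
3 | dichloroketene | ClC(Cl)=C=O | intermediate (not isolated)
4 | 4,4-dichloro-3-pentylcyclobut-2-en-1-one | CCCCCC1=CC(=O)C1(Cl)Cl | intermediate
5 | 4-chloro-3-pentylcyclobut-2-en-1-one (racemic) | CCCCCC1=CC(=O)C1Cl | intermediate
6 | methyl 2-hydroxy-4-methoxy-6-methylbenzoate | COC(=O)c1c(C)cc(OC)cc1O | starting material
7 | sodium 5-methoxy-2-(methoxycarbonyl)-3-methylphenolate | COC(=O)c1c(C)cc(OC)cc1[O-].[Na+] | intermediate (not isolated)
8 | methyl 4-methoxy-2-(methoxymethoxy)-6-methylbenzoate | COCOc1cc(OC)cc(C)c1C(=O)OC | intermediate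
9 | N-methoxy-N-methylhexanamide | CCCCCC(=O)N(C)OC | starting material
10 | methyl 2-(lithiomethyl)-4-methoxy-6-(methoxymethoxy)benzoate | [Li]Cc1cc(OC)cc(OCOC)c1C(=O)OC | intermediate (not isolated)
11 | lithium 2-[methoxy(methyl)amino]-1-[5-methoxy-2-(methoxycarbonyl)-3-(methoxymethoxy)phenyl]heptan-2-olate (racemic) | CCCCCC(O[Li])(Cc1cc(OC)cc(OCOC)c1C(=O)OC)N(C)OC | intermediate (not isolated)
12 | methyl 4-methoxy-2-(methoxymethoxy)-6-(2-oxoheptyl)benzoate | CCCCCC(=O)Cc1cc(OC)cc(OCOC)c1C(=O)OC | intermediate
13 | methyl 2-hydroxy-4-methoxy-6-(2-oxoheptyl)benzoate | CCCCCC(=O)Cc1cc(OC)cc(O)c1C(=O)OC | intermediate (not isolated)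
14 | 8-hydroxy-6-methoxy-3-pentyl-1H-isochromen-1-one | CCCCCc1cc2cc(OC)cc(O)c2c(=O)o1 | intermediate
15 | 4-[(6-methoxy-1-oxo-3-pentyl-1H-isochromen-8-yl)oxy]-3-pentylcyclobut-2-en-1-one (racemic) | CCCCCC1=CC(=O)C1Oc1cc(OC)cc2cc(CCCCC)oc(=O)c12 | intermediate
16 | ethoxyacetylene (ethoxyethyne) | C#COCC | starting material
17 | (3E)-4-[(6-methoxy-1-oxo-3-pentyl-1H-isochromen-8-yl)oxy]-3-pentylbuta-1,3-dien-1-one | O=C=C/C(CCCCC)=C/Oc1cc(OC)cc2cc(CCCCC)oc(=O)c12 | intermediate (not isolated)
18 | 3-ethoxy-4-{(1E)-1-[(6-methoxy-1-oxo-3-pentyl-1H-isochromen-8-yl)oxy]hept-1-en-2-yl}cyclobut-2-en-1-one (racemic) | O=C1C=C(OCC)C1/C(CCCCC)=C/Oc1cc(OC)cc2cc(CCCCC)oc(=O)c12 | intermediate (not isolated)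
19 | (3E,5E)-3-ethoxy-6-[(6-methoxy-1-oxo-3-pentyl-1H-isochromen-8-yl)oxy]-5-pentylhexa-1,3,5-trien-1-one | O=C=C/C(OCC)=C\C(CCCCC)=C\Oc1cc(OC)cc2cc(CCCCC)oc(=O)c12 | intermediate (not isolated)
20 | 3-ethoxy-6-[(6-methoxy-1-oxo-3-pentyl-1H-isochromen-8-yl)oxy]-5-pentylcyclohexa-2,4-dien-1-one (racemic) | O=C1C=C(OCC)C=C(CCCCC)C1Oc1cc(OC)cc2cc(CCCCC)oc(=O)c12 | intermediate (not isolated)
21 | 8-(4-ethoxy-2-hydroxy-6-pentylphenoxy)-6-methoxy-3-pentyl-1H-isochromen-1-one | CCCCCc1cc(OCC)cc(O)c1Oc1cc(OC)cc2cc(CCCCC)oc(=O)c12 | intermediate
22 | 8-(2,4-dihydroxy-6-pentylphenoxy)-6-hydroxy-3-pentyl-1H-isochromen-1-one | CCCCCc1cc2cc(O)cc(Oc3c(O)cc(O)cc3CCCCC)c2c(=O)o1 | target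

**Step count and risks**

Total steps: 8. Longest linear sequence: 6 steps (steps 3 to 8, from compound 6). The cyclobutenone branch (steps 1 and 2) joins at step 6.

Steps most likely to fail:

1. Step 6 (etherification). The hydrogen-bonded, peri-hindered phenoxide may displace the secondary cyclobutenyl chloride too slowly. That would leave time for attack of phenoxide or carbonate at the strained carbonyl with ring cleavage, or for base-induced decomposition of the chloride. The fallback sets out from 14 and returns at 15; it moves the ether formation to a primary carbon and builds the four-membered ring afterwards. O-alkylation of 14 with 2-chloro-N,N-dimethylacetamide (K2CO3, DMF, 60 °C) should give 2-[(6-methoxy-1-oxo-3-pentyl-1H-isochromen-8-yl)oxy]-N,N-dimethylacetamide F1. Activation with Tf2O and 2,4,6-collidine in 1,2-dichloroethane should give N-{2-[(6-methoxy-1-oxo-3-pentyl-1H-isochromen-8-yl)oxy]ethenylidene}-N-methylmethanaminium triflate F2. In the presence of excess 1, a keteniminium–alkyne [2+2] cycloaddition (terminal alkyne carbon to the iminium carbon, hence pentyl on C3) should give N-{4-[(6-methoxy-1-oxo-3-pentyl-1H-isochromen-8-yl)oxy]-3-pentylcyclobut-2-en-1-ylidene}-N-methylmethanaminium triflate F3. Hydrolysis with aqueous NaHCO3 then gives 15.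

2. Step 2 (monodechlorination). Reduction may run on past the monochloride, and ZnCl2 may promote 1,3-migration of chloride before or during reduction; both erode the supply of the C4 chloride. The fallback sets out from 1 and returns at 5; it introduces a single chlorine from the start, so no selective reduction is needed. 2-Chloro-N,N-dimethylacetamide with Tf2O and 2,4,6-collidine in 1,2-dichloroethane should give N-(2-chloroethenylidene)-N-methylmethanaminium triflate F4. Its [2+2] cycloaddition with 1 should give N-(4-chloro-3-pentylcyclobut-2-en-1-ylidene)-N-methylmethanaminium triflate F5, and aqueous hydrolysis gives 5.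

3. Step 7 (benzannulation). The vinylketene may be captured by the newly formed phenol (ester formation) or may dimerise, and the ynol ether may fragment thermally before it is consumed. The fallback sets out from 14 and returns at 22; it couples a finished pendant ring instead of building it. 1,3-Dimethoxy-5-pentylbenzene (olivetol dimethyl ether, purchased) is iodinated with N-iodosuccinimide in MeCN between the pentyl group and a methoxyl to give 1-iodo-2,4-dimethoxy-6-pentylbenzene F6. Ullmann etherification of 14 with F6 (CuI, picolinic acid, K3PO4, DMSO, 90 °C) should give 8-(2,4-dimethoxy-6-pentylphenoxy)-6-methoxy-3-pentyl-1H-isochromen-1-one F7. This coupling is demanding because the iodide is di-ortho-substituted and electron-rich. BBr3 in CH2Cl2 then removes the three methyl groups to reach 22.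

**Further compounds**

F1 | step 6 | 2-[(6-methoxy-1-oxo-3-pentyl-1H-isochromen-8-yl)oxy]-N,N-dimethylacetamide | CCCCCc1cc2cc(OC)cc(OCC(=O)N(C)C)c2c(=O)o1
F2 | step 6 | N-{2-[(6-methoxy-1-oxo-3-pentyl-1H-isochromen-8-yl)oxy]ethenylidene}-N-methylmethanaminium triflate | C[N+](C)=C=COc1cc(OC)cc2cc(CCCCC)oc(=O)c12.[O-]S(=O)(=O)C(F)(F)F
F3 | step 6 | N-{4-[(6-methoxy-1-oxo-3-pentyl-1H-isochromen-8-yl)oxy]-3-pentylcyclobut-2-en-1-ylidene}-N-methylmethanaminium triflate (racemic) | CCCCCC1=CC(=[N+](C)C)C1Oc1cc(OC)cc2cc(CCCCC)oc(=O)c12.[O-]S(=O)(=O)C(F)(F)F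
F4 | step 2 | N-(2-chloroethenylidene)-N-methylmethanaminium triflate | C[N+](C)=C=CCl.[O-]S(=O)(=O)C(F)(F)F
F5 | step 2 | N-(4-chloro-3-pentylcyclobut-2-en-1-ylidene)-N-methylmethanaminium triflate (racemic) | CCCCCC1=CC(=[N+](C)C)C1Cl.[O-]S(=O)(=O)C(F)(F)F
F6 | step 7 | 1-iodo-2,4-dimethoxy-6-pentylbenzene | CCCCCc1cc(OC)cc(OC)c1I
F7 | step 7 | 8-(2,4-dimethoxy-6-pentylphenoxy)-6-methoxy-3-pentyl-1H-isochromen-1-one | CCCCCc1cc(OC)cc(OC)c1Oc1cc(OC)cc2cc(CCCCC)oc(=O)c12
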